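**Remarks on the chemistry**

- Carotenoid numbering is used throughout. The ring is C2–C3–C4–C5–C6; C1 is the carbinol carbon (CMe2OH) on C2; C5 carries methyl and hydroxyl; C6 carries the chain through C7. Primed numbers belong to the open (ψ) end.
- Assumption: (3E,5E)-pseudoionone 12 is used as a single geometric isomer (commercial material can be a 5E/5Z mixture from which the E,E isomer is separable), because this double bond becomes C5'=C6' of the target.

## Analysis of the target

The target is (all-E,2R,5R,6S)-2,6-cyclolycopene-1,5-diol. It is a C40 lycopene-type chain in which one end is closed to a cyclopentane (C2–C6) and the other end is the unchanged ψ end with its isolated C1'=C2' alkene. Ten conjugated E double bonds run from C7=C8 to C5'=C6'. The ring carries three contiguous stereocentres: C2 (R, bearing the C1 carbinol), C5 (R, a fully substituted carbinol carbon with methyl and hydroxyl) and C6 (S, bearing the chain). The C5 hydroxyl is cis to the C7 chain, the C1 carbinol is trans to the chain, and hydroxyl and carbinol are therefore trans to each other. The polyene is sensitive to light, oxygen, acid and E/Z scrambling. Both alcohols are tertiary and ionise under acid, and the C5 hydroxyl sits homoallylic to the chromophore. The synthesis is hard for two reasons: a tertiary carbinol must be set next to a methine that becomes α to a carbonyl in any C7-based chain extension, and the ring has no handle at C3 or C4. The strategy rests on one feature. C6 is allylic to C7=C8 and C1 is a tertiary carbinol carbon, so the ring can be read as an open-chain monoterpene unit whose C5–C6 epoxide was opened at C6 by its own C1=C2 alkene, with the C1 cation then hydrated.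

## Retrosynthetic reasoning

**O–Si bonds (20 from 19).** The two tertiary hydroxyls are carried as triethylsilyl ethers to the end and released by fluoride. This keeps acid away from the polyene and from the tertiary carbinols in the last operation.

**C11=C12 (19 from 11 and 17).** This disubstituted double bond is cut because a Wittig reaction of an allylic phosphonium salt with a polyene aldehyde forms it under mild base. Its hindered Z isomer reverts thermally to E. The cut divides the molecule into a C15 ring fragment 11 and a C25 aldehyde 17, so the valuable chiral fragment enters in the last carbon–carbon bond formation.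

**C11'=C12' and the ψ end (17 from 14 and 15; 14 from 13 from 12).** The same Wittig logic cuts 17 into the symmetrical C10 dialdehyde 15 and the C15 salt 14. Salt 14 comes from ketone 12 by vinyl addition (C9'–C10' bond) and phosphine substitution with allylic transposition through carbinol 13. No stereocentre is involved, and the symmetry of 15 removes any regiochemical question.

**P–C11, C9–C10 and C7=C8 on the ring side (11 from 10 from 9 from 8).** The ring fragment is extended in the same way as the ψ end. Salt 11 arises from the bis-allylic tertiary carbinol 10 by ionisation and phosphine capture at C11. Carbinol 10 arises from methyl ketone 9 by vinyl addition. Enone 9 arises from aldehyde 8 by a stabilised-ylide olefination that makes C7=C8 without strong base. This matters because C6 in 8 is α to the carbonyl and C5 carries a β-oxygen.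

**C7 aldehyde and protection (8 from 6 from 5).** The C7 aldehyde is unmasked from a vinyl group by ozonolysis, so C6 needs only a vinyl substituent at the ring-forming stage. Both hydroxyls of 5 are silylated first. A free C5 hydroxyl β to the aldehyde would open the ring by retro-aldol reaction. A free C1 hydroxyl could trap a C6-epimerised aldehyde as a cis-fused lactol.

**Key disconnection, C2–C6 and C1–O (5 from 4).** Cutting the ring bond C2–C6 and the C1–O bond turns 5 into the acyclic cis vinyl epoxide 4. In the forward direction the C5–C6 oxirane is opened at the allylic carbon C6 by the C1=C2 alkene, and the tertiary C1 cation is captured by water. One operation makes the ring, two skeletal bonds and the stereocentres C2 and C6 (the latter by inversion). C5 is brought in unchanged from the epoxide. No other cut of the ring uses the allylic position of C6 and the tertiary nature of C1 together.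

**Vinyl epoxide from the chiral pool of reagents (4 from 3 from 2 from 1).** The vinyl group comes from methylenation of epoxy aldehyde 3, the aldehyde from epoxy alcohol 2, and 2 from nerol 1 by asymmetric epoxidation. The Z geometry of 1 is essential. It places the C4 chain and the later vinyl group cis on the oxirane, and that is what puts the C5 oxygen cis to C7 after inversion at C6.

## Alternatives that were turned down

**Alternative 1: samarium Barbier closure of an iodo keto ester.** The ring bond C4–C5 is cut. The precursor is ethyl 2-acetyl-5-iodo-3-[2-(triethylsilyloxy)propan-2-yl]pentanoate A1. In the forward step SmI2 reduces the primary iodide, and the organosamarium adds to the methyl ketone to give the hydroxy ester A2.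

- For it: chelation of samarium between ketone and ester carbonyls places the new hydroxyl cis to the ester. This is the C5-O/C7 relationship of the target, and closures of this type are very dependable. C7 arrives at the ester level, so no ozonolysis is needed. On reliability of ring closure and on the C5/C6 relationship this alternative is as strong as or stronger than the chosen route.
- Against it: the C2 stereocentre, with its bulky silyloxy-isopropyl group, must be set in absolute terms beforehand on a heavily branched acyclic acetoacetate. That needs its own asymmetric operation and a longer precursor synthesis. The key step needs SmI2 in excess, and the ester must later be adjusted to the aldehyde.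
- Comparison: the chosen route offers one catalytic asymmetric step that fixes all absolute configuration, and ring, two bonds and the C1 oxygen in a single operation four steps from nerol. It pays with a less certain key step.

**Alternative 2: limonene ring cleavage and aldol ring contraction.** The ring bond C5–C6 is cut. (R)-(+)-Limonene A3 supplies all ten carbons and the C2 configuration. Oxidative cleavage of its ring alkene gives (3R)-6-oxo-3-(prop-1-en-2-yl)heptanal A4. A secondary-amine catalyst turns the aldehyde into its enamine, whose α-carbon C6 adds to the methyl ketone C5 to give the hydroxy aldehyde A5.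

- For it: the starting material is very cheap, the sequence to the ring is very short, and C7 is delivered directly as the aldehyde. On step economy this alternative is stronger than the chosen route.
- Against it: A5 is a β-hydroxy aldehyde with an acidic α-hydrogen and a tertiary β-hydroxyl, so the usual fate of this closure is dehydration to the conjugated cyclopentene aldehyde, which erases C5 and C6. If the aldol stage can be held, the C5 configuration depends on kinetic diastereoselection in a reversible addition to a ketone. The competing closure of the ketone enol onto the aldehyde gives an acetyl cyclopentene. The isopropenyl group must also be hydrated in the presence of the aldehyde.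
- Comparison: the chosen route sets C5 by reagent control and C6 by a stereospecific inversion, and it never passes through a β-hydroxy aldehyde with a free hydroxyl.

**Alternative 3: cyclobutene ring-rearrangement metathesis.** The cut is the C3=C4 bond of a cyclopentene. The precursor is the cis-disubstituted cyclobutene A6, 2-[4-(2-hydroxypropan-2-yl)cyclobut-2-en-1-yl]but-3-en-2-ol. A ruthenium alkylidene formed at its vinyl group opens the strained ring and closes the five-membered ring, leaving C7 as a vinyl group in cyclopentene A7.

- For it: strain release drives the step, ruthenium carbenes tolerate free tertiary alcohols, and no stereocentre is formed or endangered in the key step. On predictability of the key step itself it is stronger than the chosen route.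
- Against it: all three stereocentres must be built before the key step. That includes the tertiary carbinol C5 next to the cyclobutene, which would come from a substrate-controlled addition of uncertain selectivity, and an enantiopure cis-cyclobutene from a desymmetrisation. A7 then carries a superfluous C3=C4 alkene that must be saturated in the presence of the more reactive vinyl group, which forces extra operations. Ring-opening oligomerisation of the cyclobutene also competes.
- Comparison: the chosen route builds the saturated ring directly at the correct oxidation level from an acyclic precursor in far fewer steps.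

Key step: step 4

## Route

Step 1
Reactants: 1 nerol [(2Z)-3,7-dimethylocta-2,6-dien-1-ol]
Product: 2 (2S,3R)-2,3-epoxynerol {[(2S,3R)-3-methyl-3-(4-methylpent-3-en-1-yl)oxiran-2-yl]methanol}
Conditions: Ti(OiPr)4 (cat.), L-(+)-diethyl tartrate (cat.), t-BuOOH, 4 Å molecular sieves, CH2Cl2, −20 °C
Reagents that add atoms: tert-butyl hydroperoxide, CC(C)(C)OO
Why: Katsuki–Sharpless asymmetric epoxidation; the titanium tartrate complex binds the allylic hydroxyl, so only the C2=C3 alkene reacts and the remote trisubstituted alkene is left alone. With the L-(+)-tartrate the Z allylic alcohol should give the (2S,3R) cis epoxide with high enantioselectivity, which fixes C5 of the later ring for good and C6 provisionally.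

Step 2
Reactants: 2 (2S,3R)-2,3-epoxynerol
Product: 3 (2R,3R)-3-methyl-3-(4-methylpent-3-en-1-yl)oxirane-2-carbaldehyde
Conditions: TEMPO (cat.), PhI(OAc)2, CH2Cl2, 0 °C to rt; used crude
Reagents that add atoms: none
Why: Oxoammonium (TEMPO/iodine reagent) oxidation of a primary alcohol stops at the aldehyde and is mild enough for the epoxide and the alkene; the descriptor at the aldehyde-bearing carbon changes only because of ligand priorities.

Step 3
Reactants: 3 (2R,3R)-3-methyl-3-(4-methylpent-3-en-1-yl)oxirane-2-carbaldehyde
Product: 4 (2R,3S)-2-methyl-2-(4-methylpent-3-en-1-yl)-3-vinyloxirane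
Conditions: Ph3PCH3Br, KN(SiMe3)2, THF, −78 °C to 0 °C
Reagents that add atoms: methyltriphenylphosphonium bromide, C[P+](c1ccccc1)(c1ccccc1)c1ccccc1.[Br-]
Why: Wittig methylenation with the non-stabilised ylide is fast at low temperature and is the standard way from 2,3-epoxy aldehydes to vinyl epoxides; no stereocentre is touched and the cis relationship of C4 chain and vinyl group is kept.

Step 4
Reactants: 4 (2R,3S)-2-methyl-2-(4-methylpent-3-en-1-yl)-3-vinyloxirane
Product: 5 (1R,2S,3R)-2-ethenyl-3-(2-hydroxypropan-2-yl)-1-methylcyclopentan-1-ol
Conditions: Sc(OTf)3 (10 mol %), H2O (about 5 equiv), MeNO2, high dilution, −20 °C to 0 °C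
Reagents that add atoms: water, O
Why: Sc(OTf)3 binds the oxirane oxygen and weakens the C6–O bond, whose developing positive charge is shared with the C7=C8 π bond; the trisubstituted C1=C2 alkene, held three atoms away on C5, attacks C6 through C2 from the side opposite the departing oxygen, and the tertiary C1 cation that results is quenched by water. The closest known reaction type is the Lewis-acid epoxide-initiated cation–olefin cyclisation, and within it the acid rearrangement of carotenoid 5,6-epoxides to 2,6-cyclo end groups. The cyclopentane C2–C3–C4–C5–C6 closes 5-exo-trig with respect to the alkene (C1 stays outside the ring) and in the endo sense with respect to the oxirane (both oxirane carbons end up in the ring). C5 is not touched and keeps the configuration set in step 1. C6 is inverted by the backside attack, and because the oxirane is cis (C4 chain and vinyl group on the same side) this inversion puts the C5 oxygen cis to the vinyl group. C2 is set by an envelope-like transition state in which the developing CMe2 cation lies anti to the vinyl group on C6, which gives the trans C2/C6 relationship; since C1 is then trans to the C5 oxygen, no internal ether can form and only external water can reach C1. The step needs ionisation at C6 and not at the tertiary C5, carbon–carbon bond formation ahead of direct hydrolysis, hydride shift or closure to a dihydrofuran, and water capture ahead of proton loss; allylic activation, the intramolecular five-ring closure at low temperature and a small measured amount of water are what substrate and conditions provide for this.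

Step 5
Reactants: 5 (1R,2S,3R)-2-ethenyl-3-(2-hydroxypropan-2-yl)-1-methylcyclopentan-1-ol
Product: 6 bis(triethylsilyl) ether of 5 {triethyl[(1R,2S,3R)-2-ethenyl-1-methyl-3-(2-triethylsilyloxypropan-2-yl)cyclopentyl]oxysilane}
Conditions: Et3SiOTf (3 equiv), 2,6-lutidine, CH2Cl2, −78 °C to 0 °C
Reagents that add atoms: triethylsilyl trifluoromethanesulfonate, CC[Si](CC)(CC)OS(=O)(=O)C(F)(F)F
Why: Silyl triflate with a hindered pyridine base silylates even hindered tertiary alcohols. Both hydroxyls are masked because, once C7 is an aldehyde, a free C5 hydroxyl would permit retro-aldol ring opening and a free C1 hydroxyl would permit lactol formation after C6 epimerisation.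

Step 6
Reactants: 6 bis(triethylsilyl) ether of 5
Product: 8 (1S,2R,5R)-2-methyl-2-(triethylsilyloxy)-5-[2-(triethylsilyloxy)propan-2-yl]cyclopentane-1-carbaldehyde, via secondary ozonide 7 (not isolated)
Conditions: O3, CH2Cl2, −78 °C; then PPh3, −78 °C to rt
Reagents that add atoms: ozone, [O-][O+]=O
Why: Ozonolysis (Criegee mechanism) of the only alkene in the molecule, with neutral reductive work-up, gives the C7 aldehyde without base, so C6 is not epimerised; silyl ethers are inert to ozone.

Step 7
Reactants: 8 (1S,2R,5R)-2-methyl-2-(triethylsilyloxy)-5-[2-(triethylsilyloxy)propan-2-yl]cyclopentane-1-carbaldehyde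
Product: 9 (3E)-4-{(1S,2R,5R)-2-methyl-2-(triethylsilyloxy)-5-[2-(triethylsilyloxy)propan-2-yl]cyclopentyl}but-3-en-2-one
Conditions: Ph3P=CHC(O)CH3 (3 equiv), toluene, 90 °C
Reagents that add atoms: 1-(triphenylphosphoranylidene)propan-2-one, CC(=O)C=P(c1ccccc1)(c1ccccc1)c1ccccc1
Why: Wittig reaction with a stabilised ylide is E-selective and close to neutral, so neither epimerisation at C6 nor β-elimination of the C5 silyloxy group is expected. The C6 configuration is in any case the thermodynamically preferred one (formyl group trans to the C2 substituent and to the C5 methyl).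

Step 8
Reactants: 9 (3E)-4-{(1S,2R,5R)-2-methyl-2-(triethylsilyloxy)-5-[2-(triethylsilyloxy)propan-2-yl]cyclopentyl}but-3-en-2-one
Product: 10 (4E)-3-methyl-5-{(1S,2R,5R)-2-methyl-2-(triethylsilyloxy)-5-[2-(triethylsilyloxy)propan-2-yl]cyclopentyl}penta-1,4-dien-3-ol (both epimers at the new carbinol carbon)
Conditions: CH2=CHMgBr, THF, −78 °C to 0 °C; then sat. aq NH4Cl
Reagents that add atoms: vinylmagnesium bromide, C=C[Mg]Br
Why: Grignard 1,2-addition to the methyl ketone of a β-substituted enone, as in the preparation of vinyl ionols; the new carbinol centre forms without control and is destroyed in the next step.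

Step 9
Reactants: 10 (4E)-3-methyl-5-{(1S,2R,5R)-2-methyl-2-(triethylsilyloxy)-5-[2-(triethylsilyloxy)propan-2-yl]cyclopentyl}penta-1,4-dien-3-ol
Product: 11 {(2E,4E)-3-methyl-5-[(1S,2R,5R)-2-methyl-2-(triethylsilyloxy)-5-(2-triethylsilyloxypropan-2-yl)cyclopentyl]penta-2,4-dien-1-yl}triphenylphosphonium bromide
Conditions: PPh3·HBr, CH2Cl2, 0 °C to rt; trituration or crystallisation
Reagents that add atoms: triphenylphosphine hydrobromide, [Br-].c1ccccc1[PH+](c1ccccc1)c1ccccc1
Why: Ionisation of the bis-allylic tertiary alcohol gives a pentadienyl cation that the phosphine captures at the unhindered primary terminus C11 (substitution with allylic transposition), giving the conjugated dienyl salt, expected mainly as 9E. The aprotic solvent and the silyl ether on O5 keep that oxygen from adding to the cation, and any partial loss of silyl groups here is harmless because the aldehyde stage is past.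

Step 10
Reactants: 12 (3E,5E)-pseudoionone [(3E,5E)-6,10-dimethylundeca-3,5,9-trien-2-one]
Product: 13 (4E,6E)-3,7,11-trimethyldodeca-1,4,6,10-tetraen-3-ol (racemic)
Conditions: CH2=CHMgBr, THF, −20 °C to 0 °C; then sat. aq NH4Cl
Reagents that add atoms: vinylmagnesium bromide, C=C[Mg]Br
Why: Grignard 1,2-addition to a dienyl methyl ketone, the classical first step towards the ψ-end C15 salt; the carbinol centre is lost in the next step.

Step 11
Reactants: 13 (4E,6E)-3,7,11-trimethyldodeca-1,4,6,10-tetraen-3-ol
Product: 14 [(2E,4E,6E)-3,7,11-trimethyldodeca-2,4,6,10-tetraen-1-yl]triphenylphosphonium bromide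
Conditions: PPh3·HBr, MeOH, rt; crystallisation
Reagents that add atoms: triphenylphosphine hydrobromide, [Br-].c1ccccc1[PH+](c1ccccc1)c1ccccc1
Why: The same acid-mediated substitution with allylic transposition through a delocalised cation, with phosphine capture at the primary terminus; the 2E salt is the major isomer and is purified by crystallisation.

Step 12
Reactants: 14 [(2E,4E,6E)-3,7,11-trimethyldodeca-2,4,6,10-tetraen-1-yl]triphenylphosphonium bromide; 15 (2E,4E,6E)-2,7-dimethylocta-2,4,6-trienedial (2.5 equiv)
Product: 17 apo-12'-lycopenal [(2E,4E,6E,8E,10E,12E,14E)-2,7,11,15,19-pentamethylicosa-2,4,6,8,10,12,14,18-octaenal], via phosphorus ylide 16 (not isolated)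
Conditions: NaOMe, CH2Cl2/MeOH, 0 °C to rt, slow addition of base; then heptane, 90 °C, dark (Z to E)
Reagents that add atoms: none
Why: Wittig olefination with a semi-stabilised allylic ylide; the excess of dialdehyde and the lower electrophilicity of the longer product aldehyde favour mono-olefination. The new C11'=C12' bond forms as an E/Z mixture, and the sterically hindered Z isomer reverts thermally to E.

Step 13
Reactants: 11 ring-end C15 phosphonium bromide; 17 apo-12'-lycopenal
Product: 19 1,5-bis(triethylsilyl) ether of (all-E,2R,5R,6S)-2,6-cyclolycopene-1,5-diol, via phosphorus ylide 18 (not isolated)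
Conditions: NaOMe, CH2Cl2/MeOH, 0 °C to rt, argon, dark; then heptane, 90 °C (Z to E); crystallisation
Reagents that add atoms: none
Why: Wittig olefination forms C11=C12 and completes the C40 chain; methoxide does not touch tertiary silyl ethers or the ring stereocentres. The hindered 11Z isomer isomerises thermally, and the all-E compound should be separable from a minor 9Z isomer by crystallisation.

Step 14
Reactants: 19 1,5-bis(triethylsilyl) ether of the target
Product: 20 (all-E,2R,5R,6S)-2,6-cyclolycopene-1,5-diol (target)
Conditions: Bu4NF, THF, rt to 40 °C, argon, dark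
Reagents that add atoms: none
Why: Fluoride cleavage of the two Si–O bonds under non-acidic conditions, which spares the polyene and both tertiary alcohols; no stereocentre or double bond is involved.

## Compound list

1 | nerol, (2Z)-3,7-dimethylocta-2,6-dien-1-ol | CC(C)=CCC/C(C)=C\CO | starting material
2 | (2S,3R)-2,3-epoxynerol, [(2S,3R)-3-methyl-3-(4-methylpent-3-en-1-yl)oxiran-2-yl]methanol | CC(C)=CCC[C@@]1(C)O[C@H]1CO | intermediate
3 | (2R,3R)-3-methyl-3-(4-methylpent-3-en-1-yl)oxirane-2-carbaldehyde | CC(C)=CCC[C@@]1(C)O[C@H]1C=O | intermediate
4 | (2R,3S)-2-methyl-2-(4-methylpent-3-en-1-yl)-3-vinyloxirane | CC(C)=CCC[C@@]1(C)O[C@H]1C=C | intermediate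
5 | (1R,2S,3R)-2-ethenyl-3-(2-hydroxypropan-2-yl)-1-methylcyclopentan-1-ol | C=C[C@H]1[C@H](C(C)(C)O)CC[C@@]1(C)O | intermediate
6 | bis(triethylsilyl) ether of 5 | C=C[C@H]1[C@H](C(C)(C)O[Si](CC)(CC)CC)CC[C@@]1(C)O[Si](CC)(CC)CC | intermediate
7 | secondary ozonide of 6 (3-substituted 1,2,4-trioxolane, both epimers at the trioxolane carbon) | O1COOC1[C@H]2[C@H](C(C)(C)O[Si](CC)(CC)CC)CC[C@@]2(C)O[Si](CC)(CC)CC | intermediate
8 | (1S,2R,5R)-2-methyl-2-(triethylsilyloxy)-5-[2-(triethylsilyloxy)propan-2-yl]cyclopentane-1-carbaldehyde | O=C[C@H]1[C@H](C(C)(C)O[Si](CC)(CC)CC)CC[C@@]1(C)O[Si](CC)(CC)CC | intermediate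
9 | (3E)-4-{(1S,2R,5R)-2-methyl-2-(triethylsilyloxy)-5-[2-(triethylsilyloxy)propan-2-yl]cyclopentyl}but-3-en-2-one | CC(=O)/C=C/[C@H]1[C@H](C(C)(C)O[Si](CC)(CC)CC)CC[C@@]1(C)O[Si](CC)(CC)CC | intermediate
10 | (4E)-3-methyl-5-{(1S,2R,5R)-2-methyl-2-(triethylsilyloxy)-5-[2-(triethylsilyloxy)propan-2-yl]cyclopentyl}penta-1,4-dien-3-ol, both carbinol epimers | C=CC(C)(O)/C=C/[C@H]1[C@H](C(C)(C)O[Si](CC)(CC)CC)CC[C@@]1(C)O[Si](CC)(CC)CC | intermediate
11 | {(2E,4E)-3-methyl-5-[(1S,2R,5R)-2-methyl-2-(triethylsilyloxy)-5-(2-triethylsilyloxypropan-2-yl)cyclopentyl]penta-2,4-dien-1-yl}triphenylphosphonium bromide | [Br-].c1ccccc1[P+](c1ccccc1)(c1ccccc1)C/C=C(C)/C=C/[C@H]1[C@H](C(C)(C)O[Si](CC)(CC)CC)CC[C@@]1(C)O[Si](CC)(CC)CC | intermediate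
12 | (3E,5E)-pseudoionone, (3E,5E)-6,10-dimethylundeca-3,5,9-trien-2-one | CC(C)=CCC/C(C)=C/C=C/C(C)=O | starting material
13 | (4E,6E)-3,7,11-trimethyldodeca-1,4,6,10-tetraen-3-ol, racemic | CC(C)=CCC/C(C)=C/C=C/C(C)(O)C=C | intermediate
14 | [(2E,4E,6E)-3,7,11-trimethyldodeca-2,4,6,10-tetraen-1-yl]triphenylphosphonium bromide | CC(C)=CCC/C(C)=C/C=C/C(C)=C/C[P+](c1ccccc1)(c1ccccc1)c1ccccc1.[Br-] | intermediate
15 | (2E,4E,6E)-2,7-dimethylocta-2,4,6-trienedial (C10 dialdehyde) | O=C/C(C)=C/C=C/C=C(C)/C=O | starting material
16 | phosphorus ylide of 14, [(2E,4E,6E)-3,7,11-trimethyldodeca-2,4,6,10-tetraen-1-ylidene]triphenylphosphorane | CC(C)=CCC/C(C)=C/C=C/C(C)=C/C=P(c1ccccc1)(c1ccccc1)c1ccccc1 | intermediate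
17 | apo-12'-lycopenal, (2E,4E,6E,8E,10E,12E,14E)-2,7,11,15,19-pentamethylicosa-2,4,6,8,10,12,14,18-octaenal | CC(C)=CCC/C(C)=C/C=C/C(C)=C/C=C/C(C)=C/C=C/C=C(C)/C=O | intermediate
18 | phosphorus ylide of 11 | c1ccccc1P(c1ccccc1)(c1ccccc1)=C/C=C(C)/C=C/[C@H]1[C@H](C(C)(C)O[Si](CC)(CC)CC)CC[C@@]1(C)O[Si](CC)(CC)CC | intermediate
19 | 1,5-bis(triethylsilyl) ether of (all-E,2R,5R,6S)-2,6-cyclolycopene-1,5-diol | CC(C)=CCC/C(C)=C/C=C/C(C)=C/C=C/C(C)=C/C=C/C=C(C)/C=C/C=C(C)/C=C/[C@H]1[C@H](C(C)(C)O[Si](CC)(CC)CC)CC[C@@]1(C)O[Si](CC)(CC)CC | intermediate
20 | (all-E,2R,5R,6S)-2,6-cyclolycopene-1,5-diol | CC(C)=CCC/C(C)=C/C=C/C(C)=C/C=C/C(C)=C/C=C/C=C(C)/C=C/C=C(C)/C=C/[C@H]1[C@H](C(C)(C)O)CC[C@@]1(C)O | target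

## Step count and least certain steps

Total step count: 14. Longest linear sequence: 11 steps from nerol 1 (steps 1–9, 13, 14). The three-step branch (steps 10–12) supplies aldehyde 17.

**Step 4 (key step).** Several things can go wrong:
- ionisation at the tertiary C5 instead of C6, followed by hydride shift to a ketone;
- opening of the activated oxirane by water before the alkene engages;
- closure of the allyl cation onto the oxygen to give a dihydrofuran;
- proton loss from the C1 cation instead of water capture;
- erosion of the inversion at C6 if the C6–O bond ionises fully before the alkene attacks.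

The water-related failures are the most likely, because the amount of water the oxirane tolerates is small. The fallback separates ring closure from hydration; it sets out from 4 and comes back at 5. Vinyl epoxide 4 is treated with MeAlCl2 in dry CH2Cl2 at −78 °C, so that the cyclisation ends by loss of a methyl proton and gives (1R,2S,3R)-2-ethenyl-1-methyl-3-(prop-1-en-2-yl)cyclopentan-1-ol F1. One equivalent of mCPBA with NaHCO3 in CH2Cl2 at 0 °C then epoxidises the more electron-rich 1,1-disubstituted alkene in preference to the hindered vinyl group, giving (1R,2S,3R)-2-ethenyl-1-methyl-3-(2-methyloxiran-2-yl)cyclopentan-1-ol F2 (both oxirane epimers serve). LiAlH4 in THF opens this oxirane at its CH2 terminus and gives 5. The trans arrangement of the C5 hydroxyl and the C2 side chain prevents internal ether formation throughout.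

**Step 7.** The aldehyde is flanked by a fully substituted carbon and a bulky side chain, so olefination with the weakly nucleophilic stabilised ylide may be slow. Prolonged heating invites elimination of the C5 silyloxy group or epimerisation at C6. The fallback avoids the aldehyde altogether; it sets out from 6 and comes back at 9. Cross metathesis of the vinyl group of 6 with an excess of methyl vinyl ketone, using the second-generation Hoveyda–Grubbs catalyst RuCl2(H2IMes)(=CH-C6H4-2-OiPr) in CH2Cl2 at 40 °C, gives the E enone 9 directly and makes steps 6 and 7 unnecessary.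

**Step 9.** The acid needed for ionisation may remove silyl groups. A freed C5 hydroxyl could then add to the pentadienyl cation, proton loss could give a triene instead of the salt, and the 9Z isomer may form in a larger share than wanted. The fallback reaches the salt without a cation; it sets out from 8 and comes back at 11. Horner–Wadsworth–Emmons reaction of 8 with ethyl (2E)-4-(diethoxyphosphoryl)-3-methylbut-2-enoate and LiN(SiMe3)2 in THF at −78 °C to 0 °C gives ethyl (2E,4E)-3-methyl-5-{(1S,2R,5R)-2-methyl-2-(triethylsilyloxy)-5-[2-(triethylsilyloxy)propan-2-yl]cyclopentyl}penta-2,4-dienoate F3. Reduction with i-Bu2AlH in CH2Cl2 at −78 °C gives the corresponding (2E,4E)-penta-2,4-dien-1-ol F4. CBr4 and PPh3 in CH2Cl2 at 0 °C give the (2E,4E)-5-bromo-3-methylpenta-1,3-dienyl compound F5, and PPh3 in toluene at rt then gives 11.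

**Step 13.** The semi-stabilised ylide gives Z/E mixtures at C11=C12. Incomplete isomerisation, a 9Z share carried in from 11, and oxidative or base-induced loss of the ylide would all cost the valuable ring fragment at the last carbon–carbon bond formation. The fallback reverses the order of assembly; it sets out from 11 and comes back at 19. Salt 11 is first condensed (NaOMe, CH2Cl2/MeOH) with an excess of dialdehyde 15, the most electrophilic partner, to give the ring-end C25 aldehyde (2E,4E,6E,8E,10E,12E)-2,7,11-trimethyl-13-{(1S,2R,5R)-2-methyl-2-(triethylsilyloxy)-5-[2-(triethylsilyloxy)propan-2-yl]cyclopentyl}trideca-2,4,6,8,10,12-hexaenal F6. This is then driven to 19 with an excess of the inexpensive salt 14 under the same conditions, followed by thermal isomerisation.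

## Further compounds

F1 | step 4 | (1R,2S,3R)-2-ethenyl-1-methyl-3-(prop-1-en-2-yl)cyclopentan-1-ol | C=C[C@H]1[C@H](C(C)=C)CC[C@@]1(C)O
F2 | step 4 | (1R,2S,3R)-2-ethenyl-1-methyl-3-(2-methyloxiran-2-yl)cyclopentan-1-ol, both oxirane epimers | C=C[C@H]1[C@H](C2(C)CO2)CC[C@@]1(C)O
F0 | step 7 | none | none
F3 | step 9 | ethyl (2E,4E)-3-methyl-5-{(1S,2R,5R)-2-methyl-2-(triethylsilyloxy)-5-[2-(triethylsilyloxy)propan-2-yl]cyclopentyl}penta-2,4-dienoate | CCOC(=O)/C=C(C)/C=C/[C@H]1[C@H](C(C)(C)O[Si](CC)(CC)CC)CC[C@@]1(C)O[Si](CC)(CC)CC
F4 | step 9 | (2E,4E)-3-methyl-5-{(1S,2R,5R)-2-methyl-2-(triethylsilyloxy)-5-[2-(triethylsilyloxy)propan-2-yl]cyclopentyl}penta-2,4-dien-1-ol | OC/C=C(C)/C=C/[C@H]1[C@H](C(C)(C)O[Si](CC)(CC)CC)CC[C@@]1(C)O[Si](CC)(CC)CC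
F5 | step 9 | triethyl{[(1R,2S,3R)-2-[(1E,3E)-5-bromo-3-methylpenta-1,3-dien-1-yl]-1-methyl-3-(2-triethylsilyloxypropan-2-yl)cyclopentyl]oxy}silane | BrC/C=C(C)/C=C/[C@H]1[C@H](C(C)(C)O[Si](CC)(CC)CC)CC[C@@]1(C)O[Si](CC)(CC)CC
F6 | step 13 | (2E,4E,6E,8E,10E,12E)-2,7,11-trimethyl-13-{(1S,2R,5R)-2-methyl-2-(triethylsilyloxy)-5-[2-(triethylsilyloxy)propan-2-yl]cyclopentyl}trideca-2,4,6,8,10,12-hexaenal | O=C/C(C)=C/C=C/C=C(C)/C=C/C=C(C)/C=C/[C@H]1[C@H](C(C)(C)O[Si](CC)(CC)CC)CC[C@@]1(C)O[Si](CC)(CC)CC
A1 | alternative 1 | ethyl (3R)-2-acetyl-5-iodo-3-[2-(triethylsilyloxy)propan-2-yl]pentanoate, both epimers at C2 | CCOC(=O)C(C(C)=O)[C@H](C(C)(C)O[Si](CC)(CC)CC)CCI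
A2 | alternative 1 | ethyl 2-hydroxy-2-methyl-5-[2-(triethylsilyloxy)propan-2-yl]cyclopentane-1-carboxylate with the ring configuration of the target | CCOC(=O)[C@H]1[C@H](C(C)(C)O[Si](CC)(CC)CC)CC[C@@]1(C)O
A3 | alternative 2 | (R)-(+)-limonene | CC1=CC[C@@H](CC1)C(C)=C
A4 | alternative 2 | (3R)-6-oxo-3-(prop-1-en-2-yl)heptanal | O=CC[C@H](C(C)=C)CCC(C)=O
A5 | alternative 2 | 2-hydroxy-2-methyl-5-(prop-1-en-2-yl)cyclopentane-1-carbaldehyde with the ring configuration of the target | O=C[C@H]1[C@H](C(C)=C)CC[C@@]1(C)O
A6 | alternative 3 | 2-[cis-4-(2-hydroxypropan-2-yl)cyclobut-2-en-1-yl]but-3-en-2-ol with the carbinol configuration needed for the target | C1=C[C@@H](C(C)(C)O)[C@H]1[C@](C)(O)C=C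
A7 | alternative 3 | 4-(2-hydroxypropan-2-yl)-1-methyl-5-vinylcyclopent-2-en-1-ol with the ring configuration of the target | C=C[C@H]1[C@H](C(C)(C)O)C=C[C@@]1(C)O
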